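**Assumptions.** The target SMILES has no stereocentres and marchantin H is an achiral, conformationally mobile macrocycle, so no stereocontrol is needed. Only substrates and building blocks are numbered; reagents are given by name and SMILES. Compounds 1, 3, 5 and 7 are taken as catalogue materials (7 is stored cold and used promptly). The route is a paper design and has not been run.

## Retrosynthetic overview

1. Marchantin H ⇐ O‑demethylation ⇐ double Dakin oxidation of macrocyclic dialdehyde 10. The two "inner" OH groups (ring A OH, ring C OH next to the ether) are carried as CHO groups.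
2. Those same CHO groups activate both diaryl ether formations by SNAr. The 18‑membered ring is closed last at the ring A–O–ring B ether by intramolecular SNAr, not at a bibenzyl bridge (the usual Wittig/McMurry/Wurtz closure).
3. Seco‑precursor 9 ⇐ chemoselective hydrogenation of a bis(diarylalkyne) made by two Sonogashira couplings (ArI‑selective with 5, then ArBr with 7).
4. Ring C–O–ring D ether ⇐ intermolecular SNAr of fluoroaldehyde 2 with 3; 2 ⇐ directed ortho‑metalation/formylation of 1.
5. Ring order: all four arenes are bought; the only ring formed is the 18‑membered macrocycle (step 6).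

## Route

**Step 1**
Reactants: 1, 4‑bromo‑3‑fluoroanisole
Product: 2, 3‑bromo‑2‑fluoro‑6‑methoxybenzaldehyde
Conditions: LDA (1.1 equiv), THF, −78 °C, 1 h; DMF, −78 → 0 °C; aq NH4Cl
Reagents that add atoms: N,N‑dimethylformamide, CN(C)C=O (gives the CHO carbon and oxygen)
Why: Directed ortho‑metalation: the C–H flanked by F and OMe is the most acidic site, LDA does not exchange the bromide, and the aryllithium is stable at −78 °C before formylation.

**Step 2**
Reactants: 2, 3‑bromo‑2‑fluoro‑6‑methoxybenzaldehyde (1.1 equiv); 3, 3‑ethynylphenol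
Product: 4, 3‑bromo‑2‑(3‑ethynylphenoxy)‑6‑methoxybenzaldehyde
Conditions: K2CO3, DMF, 90 °C
Reagents that add atoms: none
Why: Intermolecular SNAr: fluoride ortho to CHO (and further activated by the ortho Br) is displaced by the phenoxide; Br is meta to CHO and is not touched, and the terminal alkyne tolerates carbonate.

**Step 3**
Reactants: 4, 3‑bromo‑2‑(3‑ethynylphenoxy)‑6‑methoxybenzaldehyde; 5, 2‑fluoro‑4‑iodobenzaldehyde (1.1 equiv)
Product: 6, 3‑bromo‑2‑{3‑[(3‑fluoro‑4‑formylphenyl)ethynyl]phenoxy}‑6‑methoxybenzaldehyde
Conditions: PdCl2(PPh3)2 (2 mol%), CuI (4 mol%), Et3N/THF, rt, degassed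
Reagents that add atoms: none
Why: Sonogashira coupling: the para‑formyl aryl iodide reacts at rt, while the hindered, electron‑rich ArBr of 4 is inert with a PPh3 catalyst at rt, so 4 does not self‑couple.

**Step 4**
Reactants: 6, 3‑bromo‑2‑{3‑[(3‑fluoro‑4‑formylphenyl)ethynyl]phenoxy}‑6‑methoxybenzaldehyde; 7, 4‑ethynylphenol (1.3 equiv)
Product: 8, 2‑{3‑[(3‑fluoro‑4‑formylphenyl)ethynyl]phenoxy}‑3‑[(4‑hydroxyphenyl)ethynyl]‑6‑methoxybenzaldehyde
Conditions: Pd(PhCN)2Cl2 (5 mol%), P(t‑Bu)3·HBF4 (10 mol%), CuI (5 mol%), i‑Pr2NH, dioxane, rt → 45 °C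
Reagents that add atoms: none
Why: Sonogashira coupling of an aryl bromide with a bulky electron‑rich phosphine at near rt; the amine is too weak a base and too hindered to trigger SNAr at the fluoroaldehyde or to condense with the aldehydes.

**Step 5**
Reactants: 8, bis‑alkyne from step 4
Product: 9, 2‑{3‑[2‑(3‑fluoro‑4‑formylphenyl)ethyl]phenoxy}‑3‑[2‑(4‑hydroxyphenyl)ethyl]‑6‑methoxybenzaldehyde
Conditions: H2 (1 atm), 10% Pd/C, Ph2S (cat.), EtOAc, rt
Reagents that add atoms: none
Why: Chemoselective catalytic hydrogenation: sulfide‑poisoned Pd/C saturates both diarylalkynes to CH2CH2 while leaving aromatic aldehydes and the C–F bond intact; EtOAc avoids acetal formation.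

**Step 6**
Reactants: 9, seco fluoro‑phenol from step 5
Product: 10, macrocyclic dialdehyde (marchantin H skeleton with ring A OH = CHO, ring C inner OH = CHO, ring C outer OH = OMe)
Conditions: Cs2CO3 (3 equiv), 4 Å MS, DMF, 80 °C, syringe‑pump addition to about 2 mM
Reagents that add atoms: none
Why: Intramolecular SNAr macro‑etherification: the para‑alkyl phenoxide of ring B attacks the unhindered C–F ortho to CHO on ring A to close the 18‑membered ring. The formyl‑activated intermolecular version is routine; formyl activation in the macrocyclic version is the accepted risk. High dilution suppresses oligomers, and the only other SNAr‑capable sites (OAr/OMe on ring C) are far poorer leaving groups.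

**Step 7**
Reactants: 10, macrocyclic dialdehyde
Product: 11, marchantin H mono‑methyl ether (ring A OH and ring C inner OH free; ring C outer O as OMe)
Conditions: mCPBA (3 equiv), CH2Cl2, 0 °C → rt; then K2CO3, MeOH, rt
Reagents that add atoms: meta‑chloroperoxybenzoic acid, OOC(=O)c1cccc(Cl)c1 (one O inserted at each aryl–CHO bond)
Why: Double Dakin‑type Baeyer–Villiger oxidation: both aldehydes carry ortho oxygen donors (2‑aryloxy on ring A; 2‑aryloxy‑6‑methoxy on ring C), so aryl migration gives aryl formates, which methanolysis cleaves to the phenols.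

**Step 8**
Reactants: 11, marchantin H mono‑methyl ether
Product: 12, marchantin H
Conditions: BBr3 (5 equiv), CH2Cl2, −78 °C → rt; MeOH/H2O quench
Reagents that add atoms: none
Why: Lewis‑acid O‑demethylation of the guaiacol unit to the catechol; diaryl ethers and bibenzyl bridges are stable to BBr3.

## Compound list

1 | 4‑bromo‑3‑fluoroanisole | COc1ccc(Br)c(F)c1 | starting material
2 | 3‑bromo‑2‑fluoro‑6‑methoxybenzaldehyde | COc1ccc(Br)c(F)c1C=O | intermediate
3 | 3‑ethynylphenol | C#Cc1cccc(O)c1 | starting material
4 | 3‑bromo‑2‑(3‑ethynylphenoxy)‑6‑methoxybenzaldehyde | COc1ccc(Br)c(Oc2cccc(C#C)c2)c1C=O | intermediate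
5 | 2‑fluoro‑4‑iodobenzaldehyde | O=Cc1ccc(I)cc1F | starting material
6 | 3‑bromo‑2‑{3‑[(3‑fluoro‑4‑formylphenyl)ethynyl]phenoxy}‑6‑methoxybenzaldehyde | COc1ccc(Br)c(Oc2cccc(C#Cc3ccc(C=O)c(F)c3)c2)c1C=O | intermediate
7 | 4‑ethynylphenol | C#Cc1ccc(O)cc1 | starting material
8 | 2‑{3‑[(3‑fluoro‑4‑formylphenyl)ethynyl]phenoxy}‑3‑[(4‑hydroxyphenyl)ethynyl]‑6‑methoxybenzaldehyde | COc1ccc(C#Cc2ccc(O)cc2)c(Oc2cccc(C#Cc3ccc(C=O)c(F)c3)c2)c1C=O | intermediate
9 | 2‑{3‑[2‑(3‑fluoro‑4‑formylphenyl)ethyl]phenoxy}‑3‑[2‑(4‑hydroxyphenyl)ethyl]‑6‑methoxybenzaldehyde | COc1ccc(CCc2ccc(O)cc2)c(Oc2cccc(CCc3ccc(C=O)c(F)c3)c2)c1C=O | intermediate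
10 | macrocyclic dialdehyde (18‑membered; ring A CHO ortho to O–ring B; ring C CHO between OAr and OMe) | O=Cc1ccc2cc1Oc1ccc(cc1)CCc1ccc(OC)c(C=O)c1Oc1cccc(c1)CC2 | intermediate
11 | marchantin H mono‑methyl ether (ring C outer OMe) | Oc1ccc2cc1Oc1ccc(cc1)CCc1ccc(OC)c(O)c1Oc1cccc(c1)CC2 | intermediate
12 | marchantin H (achiral) | Oc1ccc2cc1Oc1ccc(cc1)CCc1ccc(O)c(O)c1Oc1cccc(c1)CC2 | target

## Summary

Total steps: 8. Longest linear sequence: 8 (1 → 12; building blocks 3, 5 and 7 are added directly).

Three steps most likely to fail: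

1. **Step 6 (formyl‑activated SNAr macrocyclization).** Oligomerization or sluggish closure is possible. Fallback: move the ring closure to a C–C bond. Make the ring A–O–ring B ether intermolecularly early (SNAr of a 4‑substituted 2‑fluorobenzaldehyde with the ring B phenol), carry vinyl groups on rings D and A, and close the 18‑membered ring by ring‑closing metathesis to the macrocyclic stilbene, then hydrogenate. The Dakin/BBr3 endgame is unchanged.
2. **Step 5 (alkyne hydrogenation in the presence of two ArCHO groups).** Over‑reduction of the aldehydes or stalling at the stilbene is possible. Fallback: avoid hydrogenation altogether by forming the saturated bridges directly with sp3–sp2 Suzuki–Miyaura couplings. Potassium 2‑arylethyltrifluoroborates, made from the aldehyde‑free vinylphenols, would be coupled with 5 and with the ring C bromide.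
3. **Step 4 (Sonogashira at the hindered, electron‑rich ArBr with sensitive 4‑ethynylphenol).** Fallback: change the order and protection. Couple 2 itself (before the ortho‑aryloxy group is installed) with a robustly protected alkyne, 1‑ethynyl‑4‑(4‑methoxybenzyloxy)benzene, then do the SNAr with 3 and the iodide Sonogashira with 5, hydrogenate, and remove PMB with TFA just before macrocyclization.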